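**Plan**
- Cuts, in retrosynthetic order: the seven phenols are masked as MOM ethers; ring C of the chromone is opened at O1–C2 and its C2=C3 bond is taken back to a Claisen–Schmidt union of aldehyde 24 with ring A ketone 31; the formyl carbon is removed from C5 of the dihydrobenzofuran (bromide 22); the dihydrofuran is cut at C2–C3 and O1–C2.
- Enabling feature (dihydrobenzofuran numbered O1, C2, C3, C3a, C4–C7, C7a): O1–C7a–C3a–C3, i.e. the ring B oxygen, two ring B carbons and the benzylic carbon carrying the 4-hydroxyphenyl ring, is a masked ortho-quinone methide. C2, carrying the 3,5-dihydroxyphenyl ring, is a single benzylic carbon that can arrive as a sulfonium ylide.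
- Forward order: ring B sulfone 11 and thiolanium salt 18 are made separately and their (4+1) union closes the dihydrofuran ring. The bromide then becomes the aldehyde, condensation with 31 joins the chain, iodine/DMSO closes ring C, and acid removes the MOM groups.
- Stereochemistry: C2 and C3 are both set in step 13. The absolute sense comes from C2-symmetric (2S,5S)-2,5-dimethylthiolane (from (2R,5R)-hexane-2,5-diol by double inversion), and the trans relation from an anti betaine that closes with inversion. No later step touches either centre.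

Key step: step 13

Assumption: the ylide of the (2S,5S)-thiolanium salt is taken to react through the same ylide face that this sulfide uses in benzylidene transfer to aldehydes (there the (2R,5R)-sulfide leads to (S,S)-stilbene oxides), which corresponds to the (2S,3S) dihydrobenzofuran.

**Route**

Step 1
Reactants: 1 2,5-dihydroxybenzaldehyde
Product: 2 2,5-bis(methoxymethoxy)benzaldehyde
Conditions: NaH, MOMCl, DMF, 0 °C to rt
Reagents that add atoms: chloromethyl methyl ether (MOMCl), COCCl
Why: Williamson-type O-alkylation of both phenoxides gives base-stable MOM ethers that are removed only in the final acid step.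

Step 2
Reactants: 2 2,5-bis(methoxymethoxy)benzaldehyde
Product: 4 2,5-bis(methoxymethoxy)phenol, via aryl formate 3 (not isolated)
Conditions: mCPBA, CH2Cl2, 0 °C to rt; then K2CO3 (cat.), MeOH, rt
Reagents that add atoms: meta-chloroperoxybenzoic acid (mCPBA), O=C(OO)c1cccc(Cl)c1
Why: In this Baeyer–Villiger (Dakin-type) oxidation the electron-rich aryl group migrates in preference to hydride, and methanolysis of the formate leaves the single free phenol that later becomes O1.

Step 3
Reactants: 4 2,5-bis(methoxymethoxy)phenol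
Product: 5 2-hydroxy-3,6-bis(methoxymethoxy)benzaldehyde
Conditions: MgCl2, Et3N, (CH2O)n, MeCN, reflux
Reagents that add atoms: paraformaldehyde (as formaldehyde), C=O
Why: The magnesium-mediated ortho-formylation of phenols (Casnati–Skattebøl) delivers formaldehyde only to the one free ortho carbon, the future C3a, and hydride transfer to a second formaldehyde gives the aldehyde.

Step 4
Reactants: 5 2-hydroxy-3,6-bis(methoxymethoxy)benzaldehyde
Product: 6 5-bromo-2-hydroxy-3,6-bis(methoxymethoxy)benzaldehyde
Conditions: NBS, MeCN, 0 °C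
Reagents that add atoms: N-bromosuccinimide, O=C1CCC(=O)N1Br
Why: Electrophilic aromatic bromination should go para to the free phenol (also ortho to an OMOM group and meta to the formyl group), since the only other open position is para to the formyl group and deactivated.

Step 5
Reactants: 7 4-bromophenol
Product: 8 1-bromo-4-(methoxymethoxy)benzene
Conditions: NaH, MOMCl, DMF, 0 °C to rt
Reagents that add atoms: chloromethyl methyl ether (MOMCl), COCCl
Why: Williamson-type MOM ether formation masks the phenol so that the aryl bromide can be turned into a Grignard reagent.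

Step 6
Reactants: 6 5-bromo-2-hydroxy-3,6-bis(methoxymethoxy)benzaldehyde; 8 1-bromo-4-(methoxymethoxy)benzene
Product: 10 racemic 4-bromo-2-{hydroxy[4-(methoxymethoxy)phenyl]methyl}-3,6-bis(methoxymethoxy)phenol, via aryl Grignard reagent 9 (not isolated)
Conditions: 8, Mg, THF, reflux; solution of 9 (2.5 equiv) cannulated onto 6, THF, 0 °C; aq NH4Cl
Reagents that add atoms: none
Why: Grignard addition to the aldehyde after the first equivalent has deprotonated the phenol, with no exchange at the aryl bromide of 6 at 0 °C; the racemic carbinol centre is erased in step 13.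

Step 7
Reactants: 10 racemic 4-bromo-2-{hydroxy[4-(methoxymethoxy)phenyl]methyl}-3,6-bis(methoxymethoxy)phenol
Product: 11 racemic 4-bromo-3,6-bis(methoxymethoxy)-2-{[4-(methoxymethoxy)phenyl](4-methylbenzenesulfonyl)methyl}phenol
Conditions: p-TolSO2H (1.5 equiv), 4 Å MS, CH2Cl2, 0 °C to rt
Reagents that add atoms: p-toluenesulfinic acid, Cc1ccc(S(=O)O)cc1
Why: SN1-type substitution of the ortho-hydroxy benzhydrol, which ionises readily because of the phenol and the para-alkoxyphenyl ring, with S-alkylation of the sulfinate giving the sulfone under acidity too weak to cleave aryl MOM ethers.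

Step 8
Reactants: 12 (2R,5R)-hexane-2,5-diol
Product: 13 (2R,5R)-hexane-2,5-diyl dimethanesulfonate
Conditions: MsCl, Et3N, CH2Cl2, 0 °C
Reagents that add atoms: methanesulfonyl chloride, CS(=O)(=O)Cl
Why: O-sulfonylation activates both secondary alcohols without touching the C–O bonds, so both centres keep their configuration.

Step 9
Reactants: 13 (2R,5R)-hexane-2,5-diyl dimethanesulfonate
Product: 14 (2S,5S)-2,5-dimethylthiolane
Conditions: Na2S·9H2O, EtOH, 50 °C
Reagents that add atoms: sodium sulfide, [Na+].[Na+].[S-2]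
Why: Double SN2 displacement by sulfide (the second one a 5-exo-tet ring closure) inverts both carbons and gives the C2-symmetric (2S,5S)-thiolane.

Step 10
Reactants: 15 3,5-dihydroxybenzyl alcohol
Product: 16 [3,5-bis(methoxymethoxy)phenyl]methanol
Conditions: MOMCl (2.1 equiv), K2CO3, acetone, 0 °C to rt
Reagents that add atoms: chloromethyl methyl ether (MOMCl), COCCl
Why: Chemoselective Williamson alkylation, since K2CO3 deprotonates only the two phenols and the benzylic alcohol stays free.

Step 11
Reactants: 16 [3,5-bis(methoxymethoxy)phenyl]methanol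
Product: 17 1-(bromomethyl)-3,5-bis(methoxymethoxy)benzene
Conditions: CBr4, PPh3, CH2Cl2, 0 °C
Reagents that add atoms: carbon tetrabromide, BrC(Br)(Br)Br
Why: The Appel reaction turns the primary benzylic alcohol into the bromide under neutral conditions that leave the MOM ethers intact.

Step 12
Reactants: 17 1-(bromomethyl)-3,5-bis(methoxymethoxy)benzene; 14 (2S,5S)-2,5-dimethylthiolane
Product: 18 (2S,5S)-1-[3,5-bis(methoxymethoxy)benzyl]-2,5-dimethylthiolan-1-ium tetrafluoroborate
Conditions: NaBF4, CH2Cl2/H2O, rt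
Reagents that add atoms: sodium tetrafluoroborate, [Na+].F[B-](F)(F)F
Why: SN2 S-alkylation of the sulfide, driven to completion by exchange of bromide for the non-nucleophilic tetrafluoroborate, gives a single salt because the two lone pairs of the C2-symmetric sulfide are equivalent.

Step 13
Reactants: 11 racemic 4-bromo-3,6-bis(methoxymethoxy)-2-{[4-(methoxymethoxy)phenyl](4-methylbenzenesulfonyl)methyl}phenol; 18 (2S,5S)-1-[3,5-bis(methoxymethoxy)benzyl]-2,5-dimethylthiolan-1-ium tetrafluoroborate
Product: 22 (2S,3S)-2-[3,5-bis(methoxymethoxy)phenyl]-5-bromo-4,7-bis(methoxymethoxy)-3-[4-(methoxymethoxy)phenyl]-2,3-dihydro-1-benzofuran, via ortho-quinone methide 19 (not isolated), via sulfonium ylide 20 (not isolated), via betaine 21 (not isolated)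
Conditions: 18 (1.3 equiv), Cs2CO3 (3 equiv), CH2Cl2, −20 °C to rt
Reagents that add atoms: none
Why: Cs2CO3 deprotonates the phenol of 11, which expels p-toluenesulfinate by 1,4-elimination to give ortho-quinone methide 19, and also deprotonates 18 to the benzylic ylide 20; the ylide carbon adds to the exocyclic methide carbon in a conjugate addition that restores the aromaticity of ring B, and the phenoxide of betaine 21 then displaces the sulfide. The closest known reaction type is the formal (4+1) annulation of ortho-quinone methides, released from 2-(1-tosylalkyl)phenols by Cs2CO3, with sulfonium ylides to give trans-2,3-disubstituted 2,3-dihydrobenzofurans. The dihydrofuran ring closes by 5-exo-tet SN2 attack of O1 on C2 with inversion at C2. C2 is controlled by the C2-symmetric thiolanium unit, whose ring methyl groups fix the ylide conformation and shield one face of the ylide carbon, and C3 is controlled by the anti approach of the two partners in the C–C bond formation, which leaves the two aryl groups trans after ring closure. The step needs trans selectivity, one absolute sense and one ring-closing oxygen: the irreversible anti addition and the invertive closure should give trans, the sulfide should give the absolute sense, and 11 has only one free phenol, ortho to the sulfonyl carbon, so only O1–C7a–C3a–C3 can serve as the four-atom unit while the bromine at C5 is kept for step 14.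

Step 14
Reactants: 22 (2S,3S)-2-[3,5-bis(methoxymethoxy)phenyl]-5-bromo-4,7-bis(methoxymethoxy)-3-[4-(methoxymethoxy)phenyl]-2,3-dihydro-1-benzofuran
Product: 24 (2S,3S)-2-[3,5-bis(methoxymethoxy)phenyl]-4,7-bis(methoxymethoxy)-3-[4-(methoxymethoxy)phenyl]-2,3-dihydro-1-benzofuran-5-carbaldehyde, via aryllithium 23 (not isolated)
Conditions: n-BuLi, THF, −78 °C; DMF, −78 to 0 °C; aq NH4Cl
Reagents that add atoms: N,N-dimethylformamide, CN(C)C=O
Why: Bromine–lithium exchange at −78 °C is faster than ortho-lithiation or benzylic deprotonation, and formylation of the aryllithium with DMF gives the aldehyde without involving C2 or C3.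

Step 15
Reactants: 25 2-methylresorcinol (2-methylbenzene-1,3-diol)
Product: 26 1,3-bis(methoxymethoxy)-2-methylbenzene
Conditions: NaH, MOMCl, DMF, 0 °C to rt
Reagents that add atoms: chloromethyl methyl ether (MOMCl), COCCl
Why: Williamson-type MOM ether formation protects the two oxygens that flank the methyl group, which become the C5 and C7 oxygens of the chromone.

Step 16
Reactants: 26 1,3-bis(methoxymethoxy)-2-methylbenzene
Product: 28 3,5-bis(methoxymethoxy)-4-methylphenol, via arylboronate 27 (not isolated)
Conditions: [Ir(OMe)(cod)]2 (cat.), 4,4'-di-tert-butyl-2,2'-bipyridine, B2pin2, THF, 80 °C; then 30% H2O2, aq NaOH, 0 °C to rt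
Reagents that add atoms: hydrogen peroxide, OO
Why: Iridium-catalysed aromatic C–H borylation is sterically governed and should take the only C–H without an ortho substituent (para to the methyl group), and oxidation of the C–B bond in the same pot gives the phenol that is distinguished from the two protected oxygens.

Step 17
Reactants: 28 3,5-bis(methoxymethoxy)-4-methylphenol
Product: 29 2-bromo-3,5-bis(methoxymethoxy)-4-methylphenol
Conditions: NBS (1.0 equiv), CH2Cl2, −78 °C
Reagents that add atoms: N-bromosuccinimide, O=C1CCC(=O)N1Br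
Why: Electrophilic bromination of the phenol can only occur at one of its two equivalent ortho positions because the para position carries the methyl group, and low temperature with one equivalent should hold it at the monobromide.

Step 18
Reactants: 29 2-bromo-3,5-bis(methoxymethoxy)-4-methylphenol
Product: 31 1-[6-hydroxy-2,4-bis(methoxymethoxy)-3-methylphenyl]-2-methoxyethan-1-one, via dilithio phenoxide 30 (not isolated)
Conditions: t-BuLi (3.1 equiv), THF, −78 °C; MeOCH2C(O)N(OMe)Me, −78 °C to rt; aq NH4Cl
Reagents that add atoms: N-methoxy-N-methyl-2-methoxyacetamide, COCC(=O)N(C)OC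
Why: Deprotonation of the phenol followed by bromine–lithium exchange gives an ortho-lithiated phenoxide that is acylated once in a Weinreb ketone synthesis, which places the methoxyacetyl group between the free phenol and an OMOM group with no regiochemical ambiguity.

Step 19
Reactants: 24 (2S,3S)-2-[3,5-bis(methoxymethoxy)phenyl]-4,7-bis(methoxymethoxy)-3-[4-(methoxymethoxy)phenyl]-2,3-dihydro-1-benzofuran-5-carbaldehyde; 31 1-[6-hydroxy-2,4-bis(methoxymethoxy)-3-methylphenyl]-2-methoxyethan-1-one
Product: 32 (2Z)-3-{(2S,3S)-2-[3,5-bis(methoxymethoxy)phenyl]-4,7-bis(methoxymethoxy)-3-[4-(methoxymethoxy)phenyl]-2,3-dihydro-1-benzofuran-5-yl}-1-[6-hydroxy-2,4-bis(methoxymethoxy)-3-methylphenyl]-2-methoxyprop-2-en-1-one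
Conditions: KOH, EtOH/THF, 0 °C to rt
Reagents that add atoms: none
Why: Claisen–Schmidt condensation (aldol addition then E1cB dehydration) between the enolisable α-methoxy ketone and the non-enolisable aldehyde should give the 2'-hydroxy-α-methoxychalcone, expected as the isomer with the aryl group trans to the carbonyl, while hydroxide cannot deprotonate C2 or C3 of the dihydrofuran.

Step 20
Reactants: 32 the 2'-hydroxy-α-methoxychalcone of step 19
Product: 33 2-{(2S,3S)-2-[3,5-bis(methoxymethoxy)phenyl]-4,7-bis(methoxymethoxy)-3-[4-(methoxymethoxy)phenyl]-2,3-dihydro-1-benzofuran-5-yl}-3-methoxy-5,7-bis(methoxymethoxy)-6-methyl-4H-chromen-4-one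
Conditions: I2 (0.1 equiv), DMSO, 110 °C
Reagents that add atoms: none
Why: In the iodine/DMSO oxidative cyclisation of 2'-hydroxychalcones the only free phenol (the one next to the ring A C–H) closes ring C by 6-endo-trig oxa-Michael addition, α-iodination and loss of HI give the chromone, DMSO reoxidises HI, and the single free phenol fixes the methyl group at C6 and not at C8.

Step 21
Reactants: 33 the hepta-MOM 3-methoxyflavone of step 20
Product: 34 2-[(2S,3S)-2-(3,5-dihydroxyphenyl)-4,7-dihydroxy-3-(4-hydroxyphenyl)-2,3-dihydro-1-benzofuran-5-yl]-5,7-dihydroxy-3-methoxy-6-methyl-4H-chromen-4-one (CNP0218412.2)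
Conditions: 3 M HCl, MeOH/THF, 50 °C
Reagents that add atoms: none
Why: Acid-catalysed acetal cleavage in methanol should remove all seven MOM ethers as dimethoxymethane, while the C3 methyl ether of the chromone and the thermodynamically favoured trans dihydrofuran centres are not affected.

**Compound list**

1 | 2,5-dihydroxybenzaldehyde | O=Cc1cc(O)ccc1O | starting material
2 | 2,5-bis(methoxymethoxy)benzaldehyde | O=Cc1cc(OCOC)ccc1OCOC | intermediate
3 | 2,5-bis(methoxymethoxy)phenyl formate (not isolated) | O=COc1cc(OCOC)ccc1OCOC | intermediate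
4 | 2,5-bis(methoxymethoxy)phenol | Oc1cc(OCOC)ccc1OCOC | intermediate
5 | 2-hydroxy-3,6-bis(methoxymethoxy)benzaldehyde | O=Cc1c(O)c(OCOC)ccc1OCOC | intermediate
6 | 5-bromo-2-hydroxy-3,6-bis(methoxymethoxy)benzaldehyde | O=Cc1c(O)c(OCOC)cc(Br)c1OCOC | intermediate
7 | 4-bromophenol | Oc1ccc(Br)cc1 | starting material
8 | 1-bromo-4-(methoxymethoxy)benzene | COCOc1ccc(Br)cc1 | intermediate
9 | [4-(methoxymethoxy)phenyl]magnesium bromide (not isolated) | COCOc1ccc([Mg]Br)cc1 | intermediate
10 | racemic 4-bromo-2-{hydroxy[4-(methoxymethoxy)phenyl]methyl}-3,6-bis(methoxymethoxy)phenol | Oc1c(OCOC)cc(Br)c(OCOC)c1C(O)c1ccc(OCOC)cc1 | intermediate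
11 | racemic 4-bromo-3,6-bis(methoxymethoxy)-2-{[4-(methoxymethoxy)phenyl](4-methylbenzenesulfonyl)methyl}phenol | Oc1c(OCOC)cc(Br)c(OCOC)c1C(c1ccc(OCOC)cc1)S(=O)(=O)c1ccc(C)cc1 | intermediate
12 | (2R,5R)-hexane-2,5-diol | C[C@@H](O)CC[C@@H](C)O | starting material
13 | (2R,5R)-hexane-2,5-diyl dimethanesulfonate | C[C@@H](OS(C)(=O)=O)CC[C@@H](C)OS(C)(=O)=O | intermediate
14 | (2S,5S)-2,5-dimethylthiolane | C[C@H]1CC[C@H](C)S1 | intermediate
15 | 3,5-dihydroxybenzyl alcohol | OCc1cc(O)cc(O)c1 | starting material
16 | [3,5-bis(methoxymethoxy)phenyl]methanol | OCc1cc(OCOC)cc(OCOC)c1 | intermediate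
17 | 1-(bromomethyl)-3,5-bis(methoxymethoxy)benzene | BrCc1cc(OCOC)cc(OCOC)c1 | intermediate
18 | (2S,5S)-1-[3,5-bis(methoxymethoxy)benzyl]-2,5-dimethylthiolan-1-ium tetrafluoroborate | C[C@H]1CC[C@H](C)[S+]1Cc1cc(OCOC)cc(OCOC)c1.F[B-](F)(F)F | intermediate
19 | 4-bromo-2,5-bis(methoxymethoxy)-6-[4-(methoxymethoxy)benzylidene]cyclohexa-2,4-dien-1-one, ortho-quinone methide, alkene geometry not fixed (not isolated) | O=C1C(OCOC)=CC(Br)=C(OCOC)C1=Cc1ccc(OCOC)cc1 | intermediate
20 | [3,5-bis(methoxymethoxy)phenyl][(2S,5S)-2,5-dimethylthiolan-1-ium-1-yl]methanide, sulfonium ylide (not isolated) | C[C@H]1CC[C@H](C)[S+]1[CH-]c1cc(OCOC)cc(OCOC)c1 | intermediate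
21 | betaine: (2S,5S)-1-{(1R,2S)-1-[3,5-bis(methoxymethoxy)phenyl]-2-[3-bromo-2,5-bis(methoxymethoxy)-6-oxidophenyl]-2-[4-(methoxymethoxy)phenyl]ethyl}-2,5-dimethylthiolan-1-ium (not isolated) | C[C@H]1CC[C@H](C)[S+]1[C@@H](c1cc(OCOC)cc(OCOC)c1)[C@@H](c1ccc(OCOC)cc1)c1c([O-])c(OCOC)cc(Br)c1OCOC | intermediate
22 | (2S,3S)-2-[3,5-bis(methoxymethoxy)phenyl]-5-bromo-4,7-bis(methoxymethoxy)-3-[4-(methoxymethoxy)phenyl]-2,3-dihydro-1-benzofuran | Brc1cc(OCOC)c2c(c1OCOC)[C@H](c1ccc(OCOC)cc1)[C@@H](c1cc(OCOC)cc(OCOC)c1)O2 | intermediate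
23 | 5-lithio derivative of 22 (lithium in place of bromine, not isolated) | [Li]c1cc(OCOC)c2c(c1OCOC)[C@H](c1ccc(OCOC)cc1)[C@@H](c1cc(OCOC)cc(OCOC)c1)O2 | intermediate
24 | (2S,3S)-2-[3,5-bis(methoxymethoxy)phenyl]-4,7-bis(methoxymethoxy)-3-[4-(methoxymethoxy)phenyl]-2,3-dihydro-1-benzofuran-5-carbaldehyde | O=Cc1cc(OCOC)c2c(c1OCOC)[C@H](c1ccc(OCOC)cc1)[C@@H](c1cc(OCOC)cc(OCOC)c1)O2 | intermediate
25 | 2-methylresorcinol | Cc1c(O)cccc1O | starting material
26 | 1,3-bis(methoxymethoxy)-2-methylbenzene | Cc1c(OCOC)cccc1OCOC | intermediate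
27 | 2-[3,5-bis(methoxymethoxy)-4-methylphenyl]-4,4,5,5-tetramethyl-1,3,2-dioxaborolane (not isolated) | Cc1c(OCOC)cc(B2OC(C)(C)C(C)(C)O2)cc1OCOC | intermediate
28 | 3,5-bis(methoxymethoxy)-4-methylphenol | Cc1c(OCOC)cc(O)cc1OCOC | intermediate
29 | 2-bromo-3,5-bis(methoxymethoxy)-4-methylphenol | Cc1c(OCOC)cc(O)c(Br)c1OCOC | intermediate
30 | lithium 2-lithio-3,5-bis(methoxymethoxy)-4-methylphenolate (not isolated) | Cc1c(OCOC)cc(O[Li])c([Li])c1OCOC | intermediate
31 | 1-[6-hydroxy-2,4-bis(methoxymethoxy)-3-methylphenyl]-2-methoxyethan-1-one | COCC(=O)c1c(O)cc(OCOC)c(C)c1OCOC | intermediate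
32 | (2Z)-3-{(2S,3S)-2-[3,5-bis(methoxymethoxy)phenyl]-4,7-bis(methoxymethoxy)-3-[4-(methoxymethoxy)phenyl]-2,3-dihydro-1-benzofuran-5-yl}-1-[6-hydroxy-2,4-bis(methoxymethoxy)-3-methylphenyl]-2-methoxyprop-2-en-1-one | O=C(c1c(O)cc(OCOC)c(C)c1OCOC)/C(OC)=C/c1cc(OCOC)c2c(c1OCOC)[C@H](c1ccc(OCOC)cc1)[C@@H](c1cc(OCOC)cc(OCOC)c1)O2 | intermediate
33 | 2-{(2S,3S)-2-[3,5-bis(methoxymethoxy)phenyl]-4,7-bis(methoxymethoxy)-3-[4-(methoxymethoxy)phenyl]-2,3-dihydro-1-benzofuran-5-yl}-3-methoxy-5,7-bis(methoxymethoxy)-6-methyl-4H-chromen-4-one | COc1c(-c2cc(OCOC)c3c(c2OCOC)[C@H](c2ccc(OCOC)cc2)[C@@H](c2cc(OCOC)cc(OCOC)c2)O3)oc2cc(OCOC)c(C)c(OCOC)c2c1=O | intermediate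
34 | 2-[(2S,3S)-2-(3,5-dihydroxyphenyl)-4,7-dihydroxy-3-(4-hydroxyphenyl)-2,3-dihydro-1-benzofuran-5-yl]-5,7-dihydroxy-3-methoxy-6-methyl-4H-chromen-4-one | COc1c(-c2cc(O)c3c(c2O)[C@H](c2ccc(O)cc2)[C@@H](c2cc(O)cc(O)c2)O3)oc2cc(O)c(C)c(O)c2c1=O | target

**Summary**

Total step count: 21.
Longest linear sequence: 11 steps (steps 1, 2, 3, 4, 6, 7, 13, 14, 19, 20, 21).

Steps most likely to fail:

1. Step 13. The thiolanium unit may discriminate the ylide faces less well toward a quinone methide than toward an aldehyde. The two alkene isomers of 19 may add with different relative topicity and erode the trans selectivity, and the ylide may decompose before capture. The fallback sets out from 11 and 17 and comes back at 22. Bromide 17 is alkylated onto thiolane (NaBF4, CH2Cl2/H2O) to give the achiral salt 1-[3,5-bis(methoxymethoxy)benzyl]thiolan-1-ium tetrafluoroborate F1. F1 and 11 with Cs2CO3 in CH2Cl2 should give, by the same annulation without asymmetric induction, the racemic trans-2,3-dihydrobenzofuran F2. Preparative HPLC on a chiral stationary phase then separates the enantiomers and delivers 22.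

2. Step 19. Enolisation of the hindered α-methoxy ketone, present as its phenoxide, may be slow, and the aldol addition to the ortho-substituted aldehyde may revert faster than it dehydrates. The fallback sets out from 24 and 31 and comes back at 33, and it also bypasses step 20. Pinnick oxidation of 24 (NaClO2, NaH2PO4, 2-methylbut-2-ene, t-BuOH/H2O) gives the dihydrobenzofuran-5-carboxylic acid F3. Steglich esterification of F3 with the phenol of 31 (DCC, DMAP, CH2Cl2) gives the aryl ester F4. Baker–Venkataraman rearrangement (LiN(SiMe3)2, THF, −78 °C to rt) moves the aroyl group to the α-carbon and gives the 2-methoxy-1,3-diketone F5. Cyclodehydration through its one free phenol (NaOAc, AcOH, 90 °C) gives 33, and step 21 follows.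

3. Step 20. The HI formed may remove the MOM ether next to the ketone before ring closure. That would free the second ortho phenol and allow closure on the wrong oxygen (methyl at C8 instead of C6), and uncovered phenol rings could then be iodinated. The fallback sets out from 32 and comes back at 33. Ring C is closed first under base with all MOM groups in place: NaOAc in refluxing EtOH should give the 3-methoxychroman-4-one (flavanone) F6 by oxa-Michael addition of the only free phenol, as a mixture of epimers at its two new centres, which are removed in the next operation. Aerobic dehydrogenation with catalytic divalent palladium (Pd(O2CCF3)2, DMSO, O2, 80 °C) then gives 33 without iodine or acid.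

**Further compounds**

F1 | step 13 | 1-[3,5-bis(methoxymethoxy)benzyl]thiolan-1-ium tetrafluoroborate | COCOc1cc(C[S+]2CCCC2)cc(OCOC)c1.F[B-](F)(F)F
F2 | step 13 | racemic trans-2-[3,5-bis(methoxymethoxy)phenyl]-5-bromo-4,7-bis(methoxymethoxy)-3-[4-(methoxymethoxy)phenyl]-2,3-dihydro-1-benzofuran (1:1 pair of enantiomers) | Brc1cc(OCOC)c2c(c1OCOC)[C@H](c1ccc(OCOC)cc1)[C@@H](c1cc(OCOC)cc(OCOC)c1)O2.Brc1cc(OCOC)c2c(c1OCOC)[C@@H](c1ccc(OCOC)cc1)[C@H](c1cc(OCOC)cc(OCOC)c1)O2
F3 | step 19 | (2S,3S)-2-[3,5-bis(methoxymethoxy)phenyl]-4,7-bis(methoxymethoxy)-3-[4-(methoxymethoxy)phenyl]-2,3-dihydro-1-benzofuran-5-carboxylic acid | OC(=O)c1cc(OCOC)c2c(c1OCOC)[C@H](c1ccc(OCOC)cc1)[C@@H](c1cc(OCOC)cc(OCOC)c1)O2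
F4 | step 19 | 2-(methoxyacetyl)-3,5-bis(methoxymethoxy)-4-methylphenyl ester of F3 | COCC(=O)c1c(OC(=O)c2cc(OCOC)c3c(c2OCOC)[C@H](c2ccc(OCOC)cc2)[C@@H](c2cc(OCOC)cc(OCOC)c2)O3)cc(OCOC)c(C)c1OCOC
F5 | step 19 | 1-[6-hydroxy-2,4-bis(methoxymethoxy)-3-methylphenyl]-2-methoxy-3-{(2S,3S)-2-[3,5-bis(methoxymethoxy)phenyl]-4,7-bis(methoxymethoxy)-3-[4-(methoxymethoxy)phenyl]-2,3-dihydro-1-benzofuran-5-yl}propane-1,3-dione (configuration at C2 of the dione not fixed) | COC(C(=O)c1c(O)cc(OCOC)c(C)c1OCOC)C(=O)c1cc(OCOC)c2c(c1OCOC)[C@H](c1ccc(OCOC)cc1)[C@@H](c1cc(OCOC)cc(OCOC)c1)O2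
F6 | step 20 | 2-{(2S,3S)-2-[3,5-bis(methoxymethoxy)phenyl]-4,7-bis(methoxymethoxy)-3-[4-(methoxymethoxy)phenyl]-2,3-dihydro-1-benzofuran-5-yl}-3-methoxy-5,7-bis(methoxymethoxy)-6-methyl-2,3-dihydro-4H-chromen-4-one (configuration at C2 and C3 of the chromanone not fixed) | COC1C(c2cc(OCOC)c3c(c2OCOC)[C@H](c2ccc(OCOC)cc2)[C@@H](c2cc(OCOC)cc(OCOC)c2)O3)Oc2cc(OCOC)c(C)c(OCOC)c2C1=O
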